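The starting material is the limiting reagent of the new recipes, each of which charges partner above it, at least 1.20 equiv. It leaves by two doors, to target and to cross product, so its ledger has few entries.

| flask | starting material | partner | second substrate | protic impurity | remark | time |
|---|---|---|---|---|---|---|
| alder | 0.20 M | 0.97 equiv | 1 equiv | 0.020 M | run made earlier |  |
| ash | 0.20 M | 4.8 equiv | 1 equiv | 0.020 M | run made earlier |  |
| Saturday's | 0.20 M | 1.20 equiv | 1.00 equiv | 0.0200 M |  | 6.0 h |
| Monday's | 0.20 M | 3.00 equiv | 1.00 equiv | 0.0200 M |  | 6.0 h |
| Sunday's | 0.20 M | 7.50 equiv | 1.00 equiv | 0.0200 M |  | 6.0 h |

- alder (time / h: target / %, starting material / %): 0.667: 37.0, 30.8; 1.33: 43.5, 15.8; 2.00: 46.6, 10.7; 2.50: 47.1, 8.1; 3.00: 46.9, 6.5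
- ash (time / h: target / %, starting material / %): 0.250: 75.5, 16.2; 0.833: 87.9, 0.7; 1.33: 89.1, 0.3; 2.00: 88.6, 0; 3.00: 88.8, 0

(standard deviation of a reading: 0.5 percentage points)

- the numbers in the tables scatter by 0.5 percentage points (one standard deviation)
- steps thought possible: starting material + partner -> target; partner -> decomposed reagent; starting material + second substrate -> cross product; partner + protic impurity -> quenched reagent; second substrate + partner -> second product

* which of the two there is more of at the end, Saturday's (cross product / target)
* which of the two there is more of at the end, Monday's (cross product / target)
* which of the two there is more of at the end, Sunday's (cross product / target)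
* how much target is there at the end, in percent of the starting material charged: Saturday's
* how much target is there at the end, in percent of the starting material charged: Monday's
* how much target is there at the end, in percent of the starting material charged: Sunday's

Here is my own reckoning. Of the two earlier runs, the ash run has the larger excess of partner, and its books at 3.00 h read:

target: 88.8%
starting material left: 0%
cross product, by difference: 11.2%

To carry this entry to other flasks, integrate the cross-product rate. With partner in large excess, the starting material and the second substrate both decay pseudo-first-order, at kT[partner] and kS[partner], the second through the step that forms second product. Let c mark a charge. Then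

x = ∫ kX [starting material] [second substrate] dt / [starting material]c = kX [second substrate]c / ((kT + kS) [partner]c)

So, with partner in large excess and second substrate charged at 1 equiv on 0.20 M of starting material, the cross-product share x times the partner charge is a constant. I call this the cross constant, M = x[partner]c, and read it from the ash run, with the scatter of that reading, as 0.108 M.

Booking the starting material as fully reacted, target takes the rest of the ledger:

Saturday's: cross product 44.8%, target 55.2%
Monday's: cross product 17.9%, target 82.1%
Sunday's: cross product 7.17%, target 92.8%

So I expect more target than cross product in each flask. In the alder run, with 0.97 equiv of partner and so no excess, M gives target 44.6%; the last reading shows 46.9% with 6.5% unspent. I therefore trust least the line for Saturday's, which has the smallest partner charge of the new recipes.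

The forecast names target, target and target as the larger for Saturday's, Monday's and Sunday's, with target at 55%, 80% and 93%. It closes the same books, holding that “all starting material is consumed”. My Monday's line stands above its figure.

The flasks give target 56.9%, 82.8% and 93.1%, against cross product 41.6%, 17.2% and 6.88%, so target leads on Saturday's, target on Monday's and target on Sunday's.

    starting material + partner → target (k = 0.140 M⁻¹ min⁻¹)
    partner → decomposed reagent (k = 9.70 × 10⁻⁴ min⁻¹)
    starting material + second substrate → cross product (k = 0.110 M⁻¹ min⁻¹)
    partner + protic impurity → quenched reagent (k = 0.0320 M⁻¹ min⁻¹)
    second substrate + partner → second product (k = 0.0730 M⁻¹ min⁻¹)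

Sunday's flask shows which entry matters. Without the step from starting material + second substrate to cross product, it gives 100% target instead of 93.1%, so that step is the main reason for the shortfall. Its size follows the partner charge: at the partner charge of Saturday's, 1.20 equiv, the recipe of Sunday's stands at 56.9% target. On a neighbour of Sunday's flask with 13.0 equiv of partner, second substrate unchanged, M gives cross product 4.14% and target 95.9%. The computed neighbour holds cross product 3.97% and target 96.0%.

Readings and results come from a simulation from invented constants.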